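Ring A is disconnected at the C4a–C5 bond. Its pattern (C5 hydroxyl para to the C8 methoxyl, C7 methoxyl, unsubstituted C6, O1 on C8a) is what a 3,4-dimethoxycyclobutenone with an alkenyl group on its saturated carbon delivers on thermal rearrangement. Heating this squarate-derived cyclobutenone gives a dienylketene that closes onto the alkene CH of ring C (future C4a). One operation thus builds ring A with all four oxygens in place and already differentiated. The precursor is a racemic cis-2-aryl-4-silyloxy-3,4-dihydro-2H-pyran (ring C with ring B attached, from a hetero-Diels–Alder reaction) carrying the cyclobutenone on its O-bearing alkene carbon; both silyl groups are TIPS.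

Key step: step 7

Remark on stereochemistry: the target is achiral, so all chiral intermediates are racemic. The SMILES show one enantiomer of the cis series. The cyclobutenone carbon of 12 and 13 is left undefined because both epimers form and both converge in step 7.

Remark on protecting groups: the C4 oxygen is carried as a TIPS ether, not a methyl-bearing silyl ether, because t-BuLi can metalate Si–CH3 groups. Both TIPS groups are removed together by fluoride before the C4 oxidation, since an aryl silyl ether cannot be kept while an alkyl one is cleaved with fluoride, and acid would ionise the electron-rich C4 benzylic position.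

Step 1
Reactants: 1 3-hydroxy-4,5-dimethoxybenzaldehyde
Product: 2 3,4-dimethoxy-5-(triisopropylsilyloxy)benzaldehyde
Conditions: TIPSCl, imidazole, DMF, rt
Reagents that add atoms: triisopropylsilyl chloride (TIPSCl), CC(C)[Si](Cl)(C(C)C)C(C)C
Why: Standard phenol O-silylation (substitution at silicon) that leaves the aldehyde untouched and gives a bulky aryl silyl ether able to withstand the Lewis acid, hydride, alkyllithium and heat used later.

Step 2
Reactants: 2 3,4-dimethoxy-5-(triisopropylsilyloxy)benzaldehyde; 3 (E)-1-methoxy-3-(trimethylsilyloxy)buta-1,3-diene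
Product: 5 rac-2-[3,4-dimethoxy-5-(triisopropylsilyloxy)phenyl]-2,3-dihydro-4H-pyran-4-one, via cycloadduct 4 (not isolated)
Conditions: ZnCl2, THF, rt; then CF3CO2H (cat.), CH2Cl2, 0 °C
Reagents that add atoms: none
Why: Lewis-acid-promoted hetero-Diels–Alder reaction in which the nucleophilic CH2 terminus of the siloxydiene bonds to the aldehyde carbon, followed by acid-induced loss of methanol and of the silyl group to the vinylogous ester, the single new stereocentre (C2) being formed racemic.

Step 3
Reactants: 5 rac-2-[3,4-dimethoxy-5-(triisopropylsilyloxy)phenyl]-2,3-dihydro-4H-pyran-4-one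
Product: 6 rac-cis-2-[3,4-dimethoxy-5-(triisopropylsilyloxy)phenyl]-3,4-dihydro-2H-pyran-4-ol
Conditions: NaBH4, CeCl3·7H2O, MeOH, −78 °C
Reagents that add atoms: none
Why: Luche 1,2-reduction of the enone, in which axial hydride delivery to the half-chair with a pseudo-equatorial aryl group should give the pseudo-equatorial alcohol cis to the aryl group (substrate control), although this centre is later oxidised away.

Step 4
Reactants: 6 rac-cis-2-[3,4-dimethoxy-5-(triisopropylsilyloxy)phenyl]-3,4-dihydro-2H-pyran-4-ol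
Product: 7 rac-cis-2-[3,4-dimethoxy-5-(triisopropylsilyloxy)phenyl]-4-(triisopropylsilyloxy)-3,4-dihydro-2H-pyran
Conditions: TIPSOTf, 2,6-lutidine, CH2Cl2, −78 → 0 °C
Reagents that add atoms: triisopropylsilyl trifluoromethanesulfonate (TIPSOTf), CC(C)[Si](OS(=O)(=O)C(F)(F)F)(C(C)C)C(C)C
Why: Base-buffered silylation of the acid-sensitive allylic alcohol, giving a silyl ether without Si–CH3 groups so that the later t-BuLi metalation is not diverted to silicon-bound methyl groups.

Step 5
Reactants: 8 dimethyl squarate (3,4-dimethoxycyclobut-3-ene-1,2-dione)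
Product: 10 3-methoxycyclobut-3-ene-1,2-dione, via hydroxycyclobutenone 9 (not isolated)
Conditions: LiAlH(OtBu)3, THF, −78 °C; aq. HCl quench; then conc. HCl (cat.), CH2Cl2, rt
Reagents that add atoms: none
Why: The mild, hindered aluminohydride adds once to a squarate carbonyl, and acid then ionises the carbinol to a methoxy-stabilised cyclobutenyl cation, water returns at the methoxy-bearing terminus and methanol is lost (the standard squarate adduct to cyclobutenedione rearrangement, a 1,3-carbonyl transposition).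

Step 6
Reactants: 7 rac-cis-2-[3,4-dimethoxy-5-(triisopropylsilyloxy)phenyl]-4-(triisopropylsilyloxy)-3,4-dihydro-2H-pyran; 10 3-methoxycyclobut-3-ene-1,2-dione
Product: 13 4-{cis-2-[3,4-dimethoxy-5-(triisopropylsilyloxy)phenyl]-4-(triisopropylsilyloxy)-3,4-dihydro-2H-pyran-6-yl}-3,4-dimethoxycyclobut-2-en-1-one, via vinyllithium 11 (not isolated), via lithium alkoxide 12 (not isolated)
Conditions: t-BuLi, THF, −78 → 0 °C; then cannulated into 10, THF, −78 °C; then MeOTf, −78 → −20 °C
Reagents that add atoms: methyl trifluoromethanesulfonate (MeOTf), COS(=O)(=O)C(F)(F)F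
Why: Glycal-type α-lithiation of the enol ether C6–H gives 11, which adds 1,2 to the ketone-like carbonyl of 10 flanked by the methoxy-bearing carbon (the other carbonyl is deactivated as a vinylogous ester), and the tertiary lithium alkoxide is O-methylated in situ by MeOTf (SN2), the new quaternary centre forming as both epimers, which is irrelevant because step 7 destroys it.

Step 7
Reactants: 13 4-{cis-2-[3,4-dimethoxy-5-(triisopropylsilyloxy)phenyl]-4-(triisopropylsilyloxy)-3,4-dihydro-2H-pyran-6-yl}-3,4-dimethoxycyclobut-2-en-1-one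
Product: 16 rac-cis-2-[3,4-dimethoxy-5-(triisopropylsilyloxy)phenyl]-7,8-dimethoxy-4-(triisopropylsilyloxy)chroman-5-ol, via dienylketene 14 (not isolated), via cyclohexadienone 15 (not isolated)
Conditions: PhMe (degassed, 0.01 M), 110 °C, Ar
Reagents that add atoms: none
Why: Heat cleaves the bond between the carbonyl carbon and the saturated carbon of the cyclobutenone in a conrotatory 4π electrocyclic opening; the donor methoxyl on that carbon rotates outward, so the dihydropyranyl group turns inward and the (Z)-dienylketene 14 results. The ketene carbon (future C5) then bonds to the pyran alkene CH (future C4a) in a thermal disrotatory 6π electrocyclisation, a six-membered carbocyclisation that closes ring A as the 4a-H cyclohexadienone 15, which enolises to the C5 phenol. The closest known reaction type is the thermal rearrangement of 4-alkenyl-4-alkoxycyclobutenones to hydroquinone monoethers (Moore-type benzannulation), documented for lithiated cyclic enol ethers added to squarates. No stereocentre is created, and the cyclobutenone centre is erased, so both epimers of 13 converge while the cis C2/C4 relationship is untouched. The only selectivity required is torquoselectivity, which the 4-methoxyl provides; closure can occur at only one alkene terminus because the other carries O1. Since C5–OH, C6–H, C7–OMe, C8–OMe and O1–C8a are all dictated by the connectivity of 13, an isomeric 5,6,7-oxygenated ring A is structurally excluded.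

Step 8
Reactants: 16 rac-cis-2-[3,4-dimethoxy-5-(triisopropylsilyloxy)phenyl]-7,8-dimethoxy-4-(triisopropylsilyloxy)chroman-5-ol
Product: 17 rac-cis-2-(3-hydroxy-4,5-dimethoxyphenyl)-7,8-dimethoxychroman-4,5-diol
Conditions: Bu4NF, THF, 0 °C → rt, Ar; pH 7 phosphate buffer work-up
Reagents that add atoms: none
Why: Fluoride-induced desilylation removes the aryl and the benzylic TIPS ether in one operation under non-acidic conditions, at the flavan-4-ol stage where basic fluoride cannot open ring C as it could in a 5-hydroxyflavanone.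

Step 9
Reactants: 17 rac-cis-2-(3-hydroxy-4,5-dimethoxyphenyl)-7,8-dimethoxychroman-4,5-diol
Product: 18 rac-5-hydroxy-2-(3-hydroxy-4,5-dimethoxyphenyl)-7,8-dimethoxychroman-4-one
Conditions: MnO2 (activated, excess), CH2Cl2, rt
Reagents that add atoms: none
Why: MnO2 oxidation is selective for the strongly activated benzylic C4 alcohol (ortho-hydroxy and para-methoxy assistance from ring A) and is known to tolerate free phenols in hydroxybenzylic alcohols, giving a ketone stabilised by the C5–OH hydrogen bond.

Step 10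
Reactants: 18 rac-5-hydroxy-2-(3-hydroxy-4,5-dimethoxyphenyl)-7,8-dimethoxychroman-4-one
Product: 20 5,3'-dihydroxy-7,8,4',5'-tetramethoxyflavone, via iodoflavanone 19 (not isolated)
Conditions: I2 (cat.), DMSO, 130 °C
Reagents that add atoms: none
Why: Iodine-mediated dehydrogenation of a flavanone (C3 iodination of the enol, loss of HI, reoxidation of HI by DMSO), a method established for flavanones with free C5 and ring B hydroxyls, introduces the C2–C3 double bond and removes the last stereocentre.

Compound list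
1 | 3-hydroxy-4,5-dimethoxybenzaldehyde | COc1cc(C=O)cc(O)c1OC | starting material
2 | 3,4-dimethoxy-5-(triisopropylsilyloxy)benzaldehyde | COc1cc(C=O)cc(O[Si](C(C)C)(C(C)C)C(C)C)c1OC | intermediate
3 | (E)-1-methoxy-3-(trimethylsilyloxy)buta-1,3-diene | CO/C=C/C(=C)O[Si](C)(C)C | starting material
4 | 2-[3,4-dimethoxy-5-(triisopropylsilyloxy)phenyl]-6-methoxy-4-(trimethylsilyloxy)-3,6-dihydro-2H-pyran (cycloadduct, diastereomer mixture) | COC1C=C(O[Si](C)(C)C)CC(O1)c2cc(OC)c(OC)c(O[Si](C(C)C)(C(C)C)C(C)C)c2 | intermediate (not isolated)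
5 | rac-2-[3,4-dimethoxy-5-(triisopropylsilyloxy)phenyl]-2,3-dihydro-4H-pyran-4-one | O=C1C[C@@H](OC=C1)c2cc(OC)c(OC)c(O[Si](C(C)C)(C(C)C)C(C)C)c2 | intermediate
6 | rac-cis-2-[3,4-dimethoxy-5-(triisopropylsilyloxy)phenyl]-3,4-dihydro-2H-pyran-4-ol | C1=C[C@H](O)C[C@@H](O1)c2cc(OC)c(OC)c(O[Si](C(C)C)(C(C)C)C(C)C)c2 | intermediate
7 | rac-cis-2-[3,4-dimethoxy-5-(triisopropylsilyloxy)phenyl]-4-(triisopropylsilyloxy)-3,4-dihydro-2H-pyran | C1=C[C@H](O[Si](C(C)C)(C(C)C)C(C)C)C[C@@H](O1)c2cc(OC)c(OC)c(O[Si](C(C)C)(C(C)C)C(C)C)c2 | intermediate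
8 | dimethyl squarate (3,4-dimethoxycyclobut-3-ene-1,2-dione) | COC1=C(OC)C(=O)C1=O | starting material
9 | 4-hydroxy-2,3-dimethoxycyclobut-2-en-1-one (racemic) | COC1=C(OC)C(=O)C1O | intermediate (not isolated)
10 | 3-methoxycyclobut-3-ene-1,2-dione (methyl semisquarate) | COC1=CC(=O)C1=O | intermediate
11 | rac-cis-2-[3,4-dimethoxy-5-(triisopropylsilyloxy)phenyl]-6-lithio-4-(triisopropylsilyloxy)-3,4-dihydro-2H-pyran | [Li]C1=C[C@H](O[Si](C(C)C)(C(C)C)C(C)C)C[C@@H](O1)c2cc(OC)c(OC)c(O[Si](C(C)C)(C(C)C)C(C)C)c2 | intermediate (not isolated)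
12 | lithium alkoxide of 4-hydroxy-3-methoxy-4-{cis-2-[3,4-dimethoxy-5-(triisopropylsilyloxy)phenyl]-4-(triisopropylsilyloxy)-3,4-dihydro-2H-pyran-6-yl}cyclobut-2-en-1-one (both epimers at the carbinol carbon) | O=C1C=C(OC)C1(O[Li])C2=C[C@H](O[Si](C(C)C)(C(C)C)C(C)C)C[C@@H](O2)c3cc(OC)c(OC)c(O[Si](C(C)C)(C(C)C)C(C)C)c3 | intermediate (not isolated)
13 | 4-{cis-2-[3,4-dimethoxy-5-(triisopropylsilyloxy)phenyl]-4-(triisopropylsilyloxy)-3,4-dihydro-2H-pyran-6-yl}-3,4-dimethoxycyclobut-2-en-1-one (racemic, both epimers at the cyclobutenone carbon) | O=C1C=C(OC)C1(OC)C2=C[C@H](O[Si](C(C)C)(C(C)C)C(C)C)C[C@@H](O2)c3cc(OC)c(OC)c(O[Si](C(C)C)(C(C)C)C(C)C)c3 | intermediate (key-step precursor)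
14 | (Z)-3,4-dimethoxy-4-{cis-2-[3,4-dimethoxy-5-(triisopropylsilyloxy)phenyl]-4-(triisopropylsilyloxy)-3,4-dihydro-2H-pyran-6-yl}buta-1,3-dien-1-one (dienylketene) | O=C=C/C(OC)=C(OC)\C1=C[C@H](O[Si](C(C)C)(C(C)C)C(C)C)C[C@@H](O1)c2cc(OC)c(OC)c(O[Si](C(C)C)(C(C)C)C(C)C)c2 | intermediate (not isolated)
15 | 2-[3,4-dimethoxy-5-(triisopropylsilyloxy)phenyl]-7,8-dimethoxy-4-(triisopropylsilyloxy)-2,3,4,4a-tetrahydro-5H-chromen-5-one (4a-H cyclohexadienone, C4a configuration undefined) | COC1=CC(=O)C2[C@H](O[Si](C(C)C)(C(C)C)C(C)C)C[C@@H](OC2=C1OC)c3cc(OC)c(OC)c(O[Si](C(C)C)(C(C)C)C(C)C)c3 | intermediate (not isolated)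
16 | rac-cis-2-[3,4-dimethoxy-5-(triisopropylsilyloxy)phenyl]-7,8-dimethoxy-4-(triisopropylsilyloxy)chroman-5-ol | COc1cc(O)c2[C@H](O[Si](C(C)C)(C(C)C)C(C)C)C[C@@H](Oc2c1OC)c3cc(OC)c(OC)c(O[Si](C(C)C)(C(C)C)C(C)C)c3 | intermediate (key-step product)
17 | rac-cis-2-(3-hydroxy-4,5-dimethoxyphenyl)-7,8-dimethoxychroman-4,5-diol | COc1cc(O)c2[C@H](O)C[C@@H](Oc2c1OC)c3cc(OC)c(OC)c(O)c3 | intermediate
18 | rac-5-hydroxy-2-(3-hydroxy-4,5-dimethoxyphenyl)-7,8-dimethoxychroman-4-one (5,3'-dihydroxy-7,8,4',5'-tetramethoxyflavanone) | COc1cc(O)c2C(=O)C[C@@H](Oc2c1OC)c3cc(OC)c(OC)c(O)c3 | intermediate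
19 | 5-hydroxy-2-(3-hydroxy-4,5-dimethoxyphenyl)-3-iodo-7,8-dimethoxychroman-4-one (C3 configuration undefined) | COc1cc(O)c2C(=O)C(I)[C@@H](Oc2c1OC)c3cc(OC)c(OC)c(O)c3 | intermediate (not isolated)
20 | 5,3'-dihydroxy-7,8,4',5'-tetramethoxyflavone | COc1cc(-c2cc(=O)c3c(O)cc(OC)c(OC)c3o2)cc(O)c1OC | target

Total step count: 10. Longest linear sequence: 9 steps (steps 1, 2, 3, 4, 6, 7, 8, 9, 10); step 5 is a one-step side branch.

Steps most likely to fail

Step 6. Metalation may be diverted to the benzylic C2–H or to ring B positions ortho to oxygen. Surplus t-BuLi may consume the sensitive dione, and in-flask O-methylation may be incomplete. Fallback, setting out from 7 and rejoining at 11 (then 13): the enol ether is oxidised with C5H5NH[CrO3Cl] (pyridinium chlorochromate) in CH2Cl2 to the δ-lactone F1. Enolisation with KN(SiMe3)2 and trapping with (PhO)2P(O)Cl at −78 °C gives the ketene acetal phosphate F2. Coupling with Me3SnSnMe3 under Pd(PPh3)4 (zerovalent palladium) and LiCl in THF gives the vinylstannane F3. Tin–lithium exchange with MeLi at −78 °C then generates 11 stoichiometrically and without any strong alkyllithium base in contact with the benzylic C–H. Addition to 10 and methylation follow as in step 6.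

Step 7. At 110 °C silanol may be lost from the ortho-hydroxybenzylic silyl ether (at the dienone or the phenol stage) through an ortho-quinone methide, with oligomerisation. The hydroquinone monoether may also be oxidised by adventitious air. Fallback, setting out from 13 and rejoining at 18: Bu4NF buffered with AcOH removes both silyl groups to give the allylic alcohol–phenol F4. MnO2 oxidises the allylic alcohol to the dihydropyranone F5. Thermolysis of F5 in dilute toluene then gives 18 directly by the same ring opening and electrocyclisation onto the α-carbon of the vinylogous ester. No benzylic leaving group is present during heating, and the product is the hydrogen-bonded, more robust flavanone.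

Step 9. The electron-rich free phenols may be oxidised in competition with the alcohol (quinone formation from the para-methoxyphenol of ring A, oxidative coupling at ring B). Fallback, setting out from 17 and rejoining at 18: Schotten–Baumann acetylation (Ac2O, aqueous NaHCO3, THF) masks only the two phenols to give the diacetate alcohol F6. Dess–Martin periodinane oxidises the remaining secondary alcohol to the diacetoxyflavanone F7. Mild deacetylation with NH4OAc in aqueous MeOH, which avoids base-induced opening of ring C, returns 18.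

Further compounds
F1 | step 6 | rac-cis-6-[3,4-dimethoxy-5-(triisopropylsilyloxy)phenyl]-4-(triisopropylsilyloxy)tetrahydro-2H-pyran-2-one | O=C1C[C@H](O[Si](C(C)C)(C(C)C)C(C)C)C[C@@H](O1)c2cc(OC)c(OC)c(O[Si](C(C)C)(C(C)C)C(C)C)c2
F2 | step 6 | rac-cis-2-[3,4-dimethoxy-5-(triisopropylsilyloxy)phenyl]-4-(triisopropylsilyloxy)-3,4-dihydro-2H-pyran-6-yl diphenyl phosphate | O=P(Oc1ccccc1)(Oc1ccccc1)OC1=C[C@H](O[Si](C(C)C)(C(C)C)C(C)C)C[C@@H](O1)c2cc(OC)c(OC)c(O[Si](C(C)C)(C(C)C)C(C)C)c2
F3 | step 6 | rac-cis-2-[3,4-dimethoxy-5-(triisopropylsilyloxy)phenyl]-4-(triisopropylsilyloxy)-6-(trimethylstannyl)-3,4-dihydro-2H-pyran | C[Sn](C)(C)C1=C[C@H](O[Si](C(C)C)(C(C)C)C(C)C)C[C@@H](O1)c2cc(OC)c(OC)c(O[Si](C(C)C)(C(C)C)C(C)C)c2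
F4 | step 7 | 4-[cis-4-hydroxy-2-(3-hydroxy-4,5-dimethoxyphenyl)-3,4-dihydro-2H-pyran-6-yl]-3,4-dimethoxycyclobut-2-en-1-one (racemic, both epimers at the cyclobutenone carbon) | O=C1C=C(OC)C1(OC)C2=C[C@H](O)C[C@@H](O2)c3cc(OC)c(OC)c(O)c3
F5 | step 7 | 4-[2-(3-hydroxy-4,5-dimethoxyphenyl)-4-oxo-3,4-dihydro-2H-pyran-6-yl]-3,4-dimethoxycyclobut-2-en-1-one (racemic, both epimers at the cyclobutenone carbon) | O=C1C=C(OC)C1(OC)C2=CC(=O)C[C@@H](O2)c3cc(OC)c(OC)c(O)c3
F6 | step 9 | rac-cis-5-acetoxy-2-(3-acetoxy-4,5-dimethoxyphenyl)-7,8-dimethoxychroman-4-ol | COc1cc(OC(C)=O)c2[C@H](O)C[C@@H](Oc2c1OC)c3cc(OC)c(OC)c(OC(C)=O)c3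
F7 | step 9 | rac-5-acetoxy-2-(3-acetoxy-4,5-dimethoxyphenyl)-7,8-dimethoxychroman-4-one | COc1cc(OC(C)=O)c2C(=O)C[C@@H](Oc2c1OC)c3cc(OC)c(OC)c(OC(C)=O)c3
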